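The number that carries these flasks is 1.70, read from Friday's last reading: the selectivity factor, the logarithm of the unreacted fraction of the left-handed charge over the same logarithm for the right-handed charge. Both hands meet the same c(reagent), so it cancels from d ln c(left-handed substrate) / d ln c(right-handed substrate). While the hands do not interconvert, the left-handed unreacted fraction is therefore the right-handed one raised to the power s, whatever the reagent does meanwhile.

| flask | left-handed substrate | right-handed substrate | reagent | temperature | remark | time |
|---|---|---|---|---|---|---|
| Friday's | 20 mM | 20 mM | 4 equiv | 80 °C | run made earlier |  |
| grey | 10 mM | 10 mM | 4.00 equiv | 90 °C |  | 8.0 min |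
| teal | 10 mM | 10 mM | 4.00 equiv | 80 °C |  | 8.0 min |

Friday's run (percent of the left-handed substrate and right-handed substrate together charged)

| time / s | right-handed substrate / % | left-handed substrate / % | left-handed product / % | right-handed product / % |
|---|---|---|---|---|
| 25.0 | 31.7 | 24.3 | 26.2 | 17.7 |
| 50.0 | 24.2 | 13.9 | 35.3 | 25.9 |
| 80.0 | 17.0 | 8.8 | 41.3 | 32.2 |
| 90.0 | 16.5 | 7.2 | 42.4 | 33.5 |

(each reading ± 0.5 percentage points)

1. which of these there is most of at the end, counted by the substrate in it, grey (right-handed substrate / left-handed substrate / left-handed product / right-handed product)
2. which of these there is most of at the end, counted by the substrate in it, teal (right-handed substrate / left-handed substrate / left-handed product / right-handed product)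
3. the largest of these amounts at the end, in percent of the left-handed substrate and right-handed substrate together charged, grey
4. the largest of these amounts at the end, in percent of the left-handed substrate and right-handed substrate together charged, teal

- reagent is single-handed; left-handed substrate and right-handed substrate are mirror images of each other, charged as a racemate, each of them at the stated concentration
- what may be going on: left-handed substrate <-> right-handed substrate; reagent + right-handed substrate -> right-handed product; reagent + left-handed substrate -> left-handed product; reagent <-> dormant form
- the earlier runs do not show what temperature does; that part of a forecast is a guess
- the handed part of reagent does not stay in what it makes, so the products of the two hands are mirror images too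

Which hand leads? The left, since s stands above 1.

How far does teal get? Teal has the same equivalents at 10 mM against Friday's 20 mM, so its reagent is charged at half Friday's concentration. Friday's last stretch has right-handed substrate falling at 0.574 /min, and as a rough estimate I take half of that for teal. Held for teal's 8.0 min from the charge, this leaves 5.02 % right-handed substrate in teal, and the power rule then gives 49.0 % left-handed product, more than the 45.0 % right-handed product. For grey, temperature is a guess, so I carry the same order over.

The forecast says left-handed product at 50 % for grey and left-handed product at 48.8 % for teal, a little below my teal figure, on the ground that “The left hand reacts about 1.7 times faster”.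

The flasks give left-handed product at 51.3 % in grey and left-handed product at 50.1 % in teal.

    left-handed substrate ⇌ right-handed substrate (k = 9.60 × 10⁻⁴ /s, Ea = 102 kJ/mol)
    reagent + right-handed substrate → right-handed product (k = 0.270 /M/s, Ea = 68.0 kJ/mol)
    reagent + left-handed substrate → left-handed product (k = 0.450 /M/s, Ea = 42.0 kJ/mol)
    reagent ⇌ dormant form (K = 0.880, k = 0.00600 /s, Ea = 109 kJ/mol, ΔH = 2.00 kJ/mol)
    (constants at 80 °C)

Put teal's 41.7 % right-handed product into the power rule and it returns 47.6 % left-handed product, against the 50.1 % teal holds. The neighbouring flask is teal with 1.00 equiv of reagent, read at the same time. Its 14.7 % right-handed product gives 22.3 % by the same rule, and that neighbouring flask holds 22.6 % left-handed product. Right-handed substrate is what the neighbouring flask holds most of, at 33.4 %.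

The readings were computed for an exercise, and the scatter is random.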